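**Plan**
Cuts: the 3'-O-benzyl group comes off last. The O1–C2 ether goes back to a primary alcohol and, one oxidation level up, to a chroman-2-ol. That lactol is cut at C4–C4a, C3–H and O1–C2 into 2-methoxyresorcinol and a 2-arylacrolein, and the acrolein is cut at C3–C1' into an aryl bromide and 2-bromoacrolein diethyl acetal.
Enabling feature: ring A carries O1 (C8a), OMe (C8) and OH (C7) on adjacent carbons, so it is 2-methoxyresorcinol. Its C4 and C6 are mirror-related, each ortho to one hydroxyl (later O1) and para to the other (later 7-OH). C4a is therefore the only nucleophilic site, and ring A needs no protecting group.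
Forward: rings A and B are bought as arenes. Ring B gets its 2',3',4',5'-oxygen pattern from syringol through a symmetric dibromide, and C2–C3–C4 is then joined to it. Pyran ring C closes on ring A in the key step, is opened by hydride and is closed again as the ether.
Stereochemistry: C3 is the only stereocentre. It is set as (S) by catalyst-controlled protonation of an enamine in the key step and is not a reacting centre afterwards.

Key step: step 7

Assumption: the sense of induction of the diamine catalyst cannot be derived with certainty for a resorcinol and an α-aryl acrolein; the diamine, available in either hand from tert-leucine, is used as the enantiomer that delivers (3S).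

Step 1
Reactants: 1 2,6-dimethoxyphenol (syringol)
Product: 2 2-(benzyloxy)-1,3-dimethoxybenzene
Conditions: BnBr, K2CO3, DMF, 60 °C
Reagents that add atoms: benzyl bromide, BrCc1ccccc1
Why: Williamson ether synthesis on the acidic phenol; the benzyl group masks the later 3'-OH and moves electrophilic attack from the position para to the free OH to the positions governed by the two methoxy groups.

Step 2
Reactants: 2 2-(benzyloxy)-1,3-dimethoxybenzene
Product: 3 3-(benzyloxy)-1,5-dibromo-2,4-dimethoxybenzene
Conditions: NBS (2.1 equiv), MeCN, 0 °C → rt, dark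
Reagents that add atoms: N-bromosuccinimide, O=C1CCC(=O)N1Br
Why: Electrophilic aromatic bromination; in a 1,2,3-trialkoxybenzene the flanked central alkoxy group is twisted out of conjugation, so both brominations go to the two equivalent carbons that are ortho to one methoxy and para to the other, which gives a symmetric dibromide.

Step 3
Reactants: 3 3-(benzyloxy)-1,5-dibromo-2,4-dimethoxybenzene
Product: 6 3-(benzyloxy)-5-bromo-2,4-dimethoxyphenol, via aryllithium 4 (not isolated), via lithium aryltrimethoxyborate 5 (not isolated)
Conditions: n-BuLi (1.0 equiv), THF, −78 °C; B(OMe)3, −78 °C → rt; AcOH, 30 % aq H2O2, 0 °C → rt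
Reagents that add atoms: hydrogen peroxide, OO
Why: Bromine–lithium exchange, borylation and boronate oxidation (1,2-aryl shift to oxygen); the two bromines are equivalent, so one equivalent of n-BuLi differentiates them, and the meta relation of Li and the remaining Br rules out aryne formation.

Step 4
Reactants: 6 3-(benzyloxy)-5-bromo-2,4-dimethoxyphenol
Product: 7 3-(benzyloxy)-1-bromo-2,4,5-trimethoxybenzene
Conditions: MeI, K2CO3, acetone, reflux
Reagents that add atoms: iodomethane, CI
Why: Williamson methylation of the only free phenol completes the ring-B pattern (Br at C1', OMe at C2', OBn at C3', OMe at C4' and C5', H at C6').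

Step 5
Reactants: 7 3-(benzyloxy)-1-bromo-2,4,5-trimethoxybenzene; 8 2-bromo-3,3-diethoxyprop-1-ene (2-bromoacrolein diethyl acetal)
Product: 11 3-(benzyloxy)-1-(3,3-diethoxyprop-1-en-2-yl)-2,4,5-trimethoxybenzene, via aryllithium 9 (not isolated), via arylzinc chloride 10 (not isolated)
Conditions: n-BuLi, THF, −78 °C; ZnCl2 (THF), −78 °C → rt; 8, Pd2(dba)3 (2 mol %), SPhos (8 mol %), THF, 50 °C
Reagents that add atoms: none
Why: Negishi coupling; bromine–lithium exchange outruns ortho-lithiation and benzylic deprotonation at −78 °C, the arylzinc tolerates the acetal, and the 1,1-disubstituted alkenyl bromide adds readily to Pd(0), so C1'–C3 forms without aqueous base.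

Step 6
Reactants: 11 3-(benzyloxy)-1-(3,3-diethoxyprop-1-en-2-yl)-2,4,5-trimethoxybenzene
Product: 12 2-[3-(benzyloxy)-2,4,5-trimethoxyphenyl]prop-2-enal
Conditions: 10 % aq oxalic acid, THF, rt, trace BHT; used at once as a cold solution
Reagents that add atoms: water, O
Why: Acid-catalysed acetal hydrolysis; the conjugated oxocarbenium ion forms easily, so a weak acid suffices and the benzyl and methyl ethers are untouched.

Step 7
Reactants: 12 2-[3-(benzyloxy)-2,4,5-trimethoxyphenyl]prop-2-enal; 13 2-methoxybenzene-1,3-diol (2-methoxyresorcinol)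
Product: 15 (3S)-3-[3-(benzyloxy)-2,4,5-trimethoxyphenyl]-8-methoxychromane-2,7-diol (anomeric mixture at C2), via hydroxy-aldehyde 14 (not isolated)
Conditions: 13 (3 equiv), N1,N1-diethyl-3,3-dimethylbutane-1,2-diamine·TfOH (20 mol %, of the handedness that gives the (3S)-lactol), CHCl3, 0 °C, 12 added over several hours; cold pH 4 buffer wash
Reagents that add atoms: none
Why: Proposed new method: the primary amine of the catalyst condenses with the α-branched enal 12 to an iminium ion, C4 of 13 attacks its unsubstituted methylene carbon (Friedel–Crafts conjugate addition, C4–C4a), and the proton lost on rearomatisation is taken up by the tertiary amine arm, leaving a secondary enamine next to an ammonium N–H. This N–H, held over one enamine face by the tert-butyl-bearing stereocentre of the catalyst, is passed to C3 within the same species, so the (3S) centre is set under catalyst control, and hydrolysis releases hydroxy-aldehyde 14. The hydroxyl ortho to the new bond then adds to the aldehyde (6-exo-trig hemiacetalisation, O1–C2) and closes the pyran ring as lactol 15, whose C2 anomers are of no consequence because C2 becomes a methylene group in step 8. The closest known reaction types are the primary-amine-catalysed Friedel–Crafts addition of indoles to α-substituted acroleins with enantioselective enamine protonation and the iminium-catalysed addition of naphthols and electron-rich phenols to enals that ends in chroman-2-ols; their combination with a resorcinol and an α-aryl acrolein has not been shown. The step needs carbon over oxygen attack (oxa-Michael addition is reversible, whereas C-attack is sealed by rearomatisation and lactol formation), a single ring-A site (C4 and C6 of 13 are equivalent and C5 is meta to both hydroxyls) and monoalkylation (excess 13 and slow addition of 12, which also holds back dimerisation of the acrolein). Loss of configuration is countered by the lactol, which withdraws the acidic α-aryl C–H from further enamine formation, by the 2'-methoxy group, which twists ring B out of the enol plane, and by low temperature with removal of the amine before concentration.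

Step 8
Reactants: 15 (3S)-3-[3-(benzyloxy)-2,4,5-trimethoxyphenyl]-8-methoxychromane-2,7-diol
Product: 16 4-{(2S)-2-[3-(benzyloxy)-2,4,5-trimethoxyphenyl]-3-hydroxypropyl}-2-methoxybenzene-1,3-diol
Conditions: NaBH4, THF/MeOH, −20 → 0 °C (crude 15)
Reagents that add atoms: none
Why: Borohydride reduction of a lactol through its ring-chain tautomer 14; hydride capture of the aldehyde at low temperature is faster than enolisation, so C3 keeps its configuration and the anomeric centre disappears.

Step 9
Reactants: 16 4-{(2S)-2-[3-(benzyloxy)-2,4,5-trimethoxyphenyl]-3-hydroxypropyl}-2-methoxybenzene-1,3-diol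
Product: 17 (3S)-3-[3-(benzyloxy)-2,4,5-trimethoxyphenyl]-8-methoxychroman-7-ol
Conditions: PPh3, DIAD, THF (0.01 M), 0 °C → rt
Reagents that add atoms: none
Why: Intramolecular Mitsunobu etherification (6-exo-tet); the primary alcohol is activated as its alkoxyphosphonium ion and displaced by the neighbouring phenol, the distal phenol cannot reach it and high dilution suppresses its intermolecular attack, and C3 is not a reacting centre.

Step 10
Reactants: 17 (3S)-3-[3-(benzyloxy)-2,4,5-trimethoxyphenyl]-8-methoxychroman-7-ol
Product: 18 (3S)-3-(3-hydroxy-2,4,5-trimethoxyphenyl)-8-methoxychroman-7-ol (target)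
Conditions: H2 (1 atm), 10 % Pd/C, EtOAc/MeOH, rt
Reagents that add atoms: none
Why: Hydrogenolysis of the aryl benzyl ether; the molecule holds no other benzylic C–O bond and C3 bears no leaving group, so the chroman and its configuration persist.

**Compound list**
1 | 2,6-dimethoxyphenol (syringol) | COc1cccc(OC)c1O | starting material
2 | 2-(benzyloxy)-1,3-dimethoxybenzene | COc1cccc(OC)c1OCc1ccccc1 | intermediate
3 | 3-(benzyloxy)-1,5-dibromo-2,4-dimethoxybenzene | COc1c(Br)cc(Br)c(OC)c1OCc1ccccc1 | intermediate
4 | [3-(benzyloxy)-5-bromo-2,4-dimethoxyphenyl]lithium | [Li]c1cc(Br)c(OC)c(OCc2ccccc2)c1OC | intermediate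
5 | lithium [3-(benzyloxy)-5-bromo-2,4-dimethoxyphenyl]trimethoxyborate | [Li+].CO[B-](OC)(OC)c1cc(Br)c(OC)c(OCc2ccccc2)c1OC | intermediate
6 | 3-(benzyloxy)-5-bromo-2,4-dimethoxyphenol | Oc1cc(Br)c(OC)c(OCc2ccccc2)c1OC | intermediate
7 | 3-(benzyloxy)-1-bromo-2,4,5-trimethoxybenzene | COc1cc(Br)c(OC)c(OCc2ccccc2)c1OC | intermediate
8 | 2-bromo-3,3-diethoxyprop-1-ene (2-bromoacrolein diethyl acetal) | CCOC(OCC)C(Br)=C | starting material
9 | [3-(benzyloxy)-2,4,5-trimethoxyphenyl]lithium | [Li]c1cc(OC)c(OC)c(OCc2ccccc2)c1OC | intermediate
10 | [3-(benzyloxy)-2,4,5-trimethoxyphenyl]zinc chloride | Cl[Zn]c1cc(OC)c(OC)c(OCc2ccccc2)c1OC | intermediate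
11 | 3-(benzyloxy)-1-(3,3-diethoxyprop-1-en-2-yl)-2,4,5-trimethoxybenzene | CCOC(OCC)C(=C)c1cc(OC)c(OC)c(OCc2ccccc2)c1OC | intermediate
12 | 2-[3-(benzyloxy)-2,4,5-trimethoxyphenyl]prop-2-enal | COc1cc(C(=C)C=O)c(OC)c(OCc2ccccc2)c1OC | intermediate
13 | 2-methoxybenzene-1,3-diol (2-methoxyresorcinol) | COc1c(O)cccc1O | starting material
14 | (2S)-2-[3-(benzyloxy)-2,4,5-trimethoxyphenyl]-3-(2,4-dihydroxy-3-methoxyphenyl)propanal | COc1cc([C@@H](C=O)Cc2ccc(O)c(OC)c2O)c(OC)c(OCc3ccccc3)c1OC | intermediate
15 | (3S)-3-[3-(benzyloxy)-2,4,5-trimethoxyphenyl]-8-methoxychromane-2,7-diol, anomeric mixture at C2 | COc1cc([C@H]2C(O)Oc3c(ccc(O)c3OC)C2)c(OC)c(OCc4ccccc4)c1OC | intermediate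
16 | 4-{(2S)-2-[3-(benzyloxy)-2,4,5-trimethoxyphenyl]-3-hydroxypropyl}-2-methoxybenzene-1,3-diol | COc1cc([C@@H](CO)Cc2ccc(O)c(OC)c2O)c(OC)c(OCc3ccccc3)c1OC | intermediate
17 | (3S)-3-[3-(benzyloxy)-2,4,5-trimethoxyphenyl]-8-methoxychroman-7-ol | COc1cc([C@H]2COc3c(ccc(O)c3OC)C2)c(OC)c(OCc4ccccc4)c1OC | intermediate
18 | (3S)-3-(3-hydroxy-2,4,5-trimethoxyphenyl)-8-methoxychroman-7-ol | COc1cc([C@H]2COc3c(ccc(O)c3OC)C2)c(OC)c(O)c1OC | target

Total steps: 10. Longest linear sequence: 10 steps (1 → 18); 8 and 13 enter as bought.

**Steps most likely to fail**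

Step 7 (proposed new method).
- Risks: poor facial selectivity in the enamine protonation, erosion of configuration through reopening of the lactol, a competing uncatalysed addition, or consumption of the acrolein by dimerisation and double alkylation.
- The fallback uses known chemistry only. It builds ring C on ring A first and sets C3 by dynamic kinetic resolution. It sets out from 13 and 7 and returns at 18.
- Friedel–Crafts acylation of 13 with 3-chloropropanoic acid in TfOH should give 3-chloro-1-(2,4-dihydroxy-3-methoxyphenyl)propan-1-one F1.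
- Aqueous NaOH closes this to 7-hydroxy-8-methoxychroman-4-one F2, and BnBr/K2CO3 gives 7-(benzyloxy)-8-methoxychroman-4-one F3.
- Pd-catalysed ketone α-arylation of F3 with 7 (Pd2(dba)3, XPhos, NaOtBu, toluene) gives the racemic isoflavanone 7-(benzyloxy)-3-[3-(benzyloxy)-2,4,5-trimethoxyphenyl]-8-methoxychroman-4-one F4.
- Asymmetric transfer hydrogenation with RuCl[(S,S)-TsDPEN](p-cymene) in HCO2H/Et3N follows. C3 epimerises through the enol while one enantiomer is reduced faster, which should give the cis alcohol (3S,4S)-7-(benzyloxy)-3-[3-(benzyloxy)-2,4,5-trimethoxyphenyl]-8-methoxychroman-4-ol F5.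
- Hydrogenolysis over Pd/C in EtOH with a little AcOH removes the benzylic C4 hydroxyl and both benzyl ethers to reach 18.

Step 5.
- Risks: sluggish coupling of the ortho-substituted, electron-rich arylzinc, loss of ethoxide from the alkenyl–palladium intermediate, or protonation of the arylmetal.
- The fallback drops the cross-coupling and installs the methylene carbon by a Mannich condensation. It sets out from 7 and returns at 12.
- Aryllithium 9 is made as before and opened onto oxirane, giving 2-[3-(benzyloxy)-2,4,5-trimethoxyphenyl]ethan-1-ol F6.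
- Dess–Martin oxidation gives 2-[3-(benzyloxy)-2,4,5-trimethoxyphenyl]acetaldehyde F7.
- Organocatalytic α-methylenation (37 % aq formaldehyde, pyrrolidine/propionic acid, i-PrOH, 45 °C) converts F7 into 12.

Step 9.
- Risks: intermolecular etherification through the free C7 phenol, which leads to oligomers, or capture of the activated alcohol by the hydrazide.
- The fallback avoids O-alkylation altogether. It sets out from 15, skips 16 and returns at 17.
- BF3·OEt2 in CH2Cl2 at −78 °C ionises the lactol to the (3S)-chroman-2-ylium oxocarbenium ion F8, which excess Et3SiH reduces at C2 (ionic hydrogenation).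
- Low temperature and a large excess of silane are needed so that hydride capture stays ahead of proton loss from C3.

**Further compounds**
F1 | step 7 | 3-chloro-1-(2,4-dihydroxy-3-methoxyphenyl)propan-1-one | COc1c(O)ccc(C(=O)CCCl)c1O
F2 | step 7 | 7-hydroxy-8-methoxychroman-4-one | COc1c(O)ccc2C(=O)CCOc12
F3 | step 7 | 7-(benzyloxy)-8-methoxychroman-4-one | COc1c(OCc3ccccc3)ccc2C(=O)CCOc12
F4 | step 7 | rac-7-(benzyloxy)-3-[3-(benzyloxy)-2,4,5-trimethoxyphenyl]-8-methoxychroman-4-one | COc1cc(C2COc3c(ccc(OCc4ccccc4)c3OC)C2=O)c(OC)c(OCc5ccccc5)c1OC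
F5 | step 7 | (3S,4S)-7-(benzyloxy)-3-[3-(benzyloxy)-2,4,5-trimethoxyphenyl]-8-methoxychroman-4-ol | COc1cc([C@H]2COc3c(ccc(OCc4ccccc4)c3OC)[C@H]2O)c(OC)c(OCc5ccccc5)c1OC
F6 | step 5 | 2-[3-(benzyloxy)-2,4,5-trimethoxyphenyl]ethan-1-ol | COc1cc(CCO)c(OC)c(OCc2ccccc2)c1OC
F7 | step 5 | 2-[3-(benzyloxy)-2,4,5-trimethoxyphenyl]acetaldehyde | COc1cc(CC=O)c(OC)c(OCc2ccccc2)c1OC
F8 | step 9 | (3S)-3-[3-(benzyloxy)-2,4,5-trimethoxyphenyl]-7-hydroxy-8-methoxychroman-2-ylium (oxocarbenium ion) | COc1cc([C@H]2C=[O+]c3c(ccc(O)c3OC)C2)c(OC)c(OCc4ccccc4)c1OC
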